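**Plan**

- Retrosynthesis: after removal of two O-benzyl groups, the first cut is the C4–aryl bond to the acylphloroglucinol ring, giving a flavan-4-ol and 1-(2,4,6-trihydroxyphenyl)dodecan-1-one. The second cut is the C3–C4 bond of the pyran ring (ring C) at the C4 ketone level, giving an aryl 1-arylvinyl ether with an ortho formyl group. The third is the O1–C2 ether bond, giving a salicylaldehyde and a bromohydrin.
- Enabling feature: C4 is a benzylic carbon of ring A ortho to the ring oxygen O1, C3 is an unsubstituted CH2, and C2 carries O1 and ring B. A formyl group at C4 and an O1-bound C2=C3 enol ether are therefore within reach for C–H addition across the double bond.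
- Forward: rings A and B are bought and joined through O1; ring C is closed at C3–C4 by rhodium-catalysed hydroacylation; the C4 ketone (the temporary oxidation level) is reduced and ionised; the acylphloroglucinol ring is attached at C4; hydrogenolysis ends the route.
- Stereochemistry: C2 (S) comes from the chiral bisphosphine on rhodium in the ring closure. C4 (R) comes from 1,3-induction by C2 when the arene adds trans to ring B on the C4 cation.

Key step: step 4

Assumption: the sense of induction of the bisphosphine in step 4 cannot be predicted with certainty; the enantiomer of the ligand is to be chosen after a first run so that the (2S) ketone is formed.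

**Route**

Step 1
Reactants: 1 2-bromo-1-[4-(benzyloxy)phenyl]ethan-1-one
Product: 2 rac-2-bromo-1-[4-(benzyloxy)phenyl]ethan-1-ol
Conditions: NaBH4, MeOH, 0 °C; aq. NH4Cl
Reagents that add atoms: none
Why: Borohydride reduction of the ketone is chemoselective at low temperature with a mildly acidic quench (the primary bromide and the benzyl ether stay), and the new stereocentre is left uncontrolled because step 3 erases it.

Step 2
Reactants: 2 rac-2-bromo-1-[4-(benzyloxy)phenyl]ethan-1-ol; 3 4-(benzyloxy)-2-hydroxybenzaldehyde
Product: 4 rac-4-(benzyloxy)-2-{2-bromo-1-[4-(benzyloxy)phenyl]ethoxy}benzaldehyde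
Conditions: PPh3, DIAD, THF, 0 °C → rt
Reagents that add atoms: none
Why: Mitsunobu etherification of the acidic ortho-formyl phenol at the activated benzylic carbinol carbon should put O1 on the future C2 and leave the bromide on the future C3; configuration is of no concern here.

Step 3
Reactants: 4 rac-4-(benzyloxy)-2-{2-bromo-1-[4-(benzyloxy)phenyl]ethoxy}benzaldehyde
Product: 5 4-(benzyloxy)-2-({1-[4-(benzyloxy)phenyl]ethenyl}oxy)benzaldehyde
Conditions: KOtBu, THF, 0 °C
Reagents that add atoms: none
Why: E2 dehydrobromination of a β-bromo ether (the classical entry to α-alkoxystyrenes) should give the 1-arylvinyl ether as the only possible alkene, since the benzylic α-oxy C–H is the only β-hydrogen; the aldehyde is not enolisable and the racemic stereocentre disappears.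

Step 4
Reactants: 5 4-(benzyloxy)-2-({1-[4-(benzyloxy)phenyl]ethenyl}oxy)benzaldehyde
Product: 7 (2S)-7-(benzyloxy)-2-[4-(benzyloxy)phenyl]chroman-4-one, via acyl-alkyl rhodacycle 6 (not isolated)
Conditions: [Rh(cod)Cl]2 (2.5 mol %), the appropriate MeO-BIPHEP enantiomer (5 mol %), AgBF4 (5 mol %), 1,4-dioxane, 60 °C
Reagents that add atoms: none
Why: Proposed new method: cationic monovalent rhodium should add oxidatively into the formyl C–H bond of 5, the tethered C2=C3 double bond should insert into the Rh–H bond with hydride going to C2 and rhodium to the CH2 terminus C3 to give rhodacycle 6 (trivalent rhodium), and C–C reductive elimination should then form the C3–C4 bond and release 7 in an isomerisation that has no by-product. The closest known reaction type is the enantioselective rhodium–bisphosphine hydroacylation of 1,1-disubstituted alkenes held ortho to an aromatic aldehyde, which gives 3-substituted indanones from 2-(1-substituted vinyl)benzaldehydes, β-aryl ketones from N-(1-arylvinyl)indole-2-carbaldehydes and six-membered benzo-fused ketones from allyl-tethered aryl aldehydes; an oxygen-bound 1-arylvinyl (enol ether) alkene has not been used in it. Ring C closes in a formal 6-endo-trig mode through the seven-membered acyl-alkyl rhodacycle. C2 is the only new stereocentre; it is set when the alkene inserts into Rh–H (or, if insertion is reversible, when one diastereomeric rhodacycle is selected for reductive elimination), and in either case the chiral bisphosphine is the controlling element, reading the different shape of the aryl and aryloxy groups on C2, with no substrate stereocentre involved. The step needs regioselectivity for the CH2 terminus (C–C bond formation at C2 would give a 2-aryl-2-methylbenzofuran-3-one), chemoselectivity against decarbonylation and enantioface selectivity: full substitution at C2 disfavours a tertiary alkyl rhodium and a quaternary reductive elimination, the short rigid tether through ring A and O1 keeps the alkene at the metal after C–H activation, and the absence of any allylic hydrogen excludes double-bond migration.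

Step 5
Reactants: 7 (2S)-7-(benzyloxy)-2-[4-(benzyloxy)phenyl]chroman-4-one
Product: 8 (2S,4S)-7-(benzyloxy)-2-[4-(benzyloxy)phenyl]chroman-4-ol
Conditions: NaBH4, MeOH/THF, 0 °C
Reagents that add atoms: none
Why: Borohydride reduction of the aryl ketone leaves C2 untouched and should give mainly the 2,4-cis alcohol; the C4 configuration does not matter because C4 is ionised in step 7.

Step 6
Reactants: 9 phloroglucinol (benzene-1,3,5-triol); 10 dodecanoyl chloride
Product: 11 1-(2,4,6-trihydroxyphenyl)dodecan-1-one
Conditions: AlCl3 (4 equiv), PhNO2, 60 °C; ice/aq. HCl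
Reagents that add atoms: none
Why: Friedel–Crafts acylation of the symmetrical, highly activated triol should stop after one acyl group because the first deactivates the ring.

Step 7
Reactants: 8 (2S,4S)-7-(benzyloxy)-2-[4-(benzyloxy)phenyl]chroman-4-ol; 11 1-(2,4,6-trihydroxyphenyl)dodecan-1-one (3 equiv)
Product: 13 1-{3-[(2S,4R)-7-(benzyloxy)-2-[4-(benzyloxy)phenyl]chroman-4-yl]-2,4,6-trihydroxyphenyl}dodecan-1-one, via flavan-4-yl cation 12 (not isolated)
Conditions: TsOH·H2O (10 mol %), 1,4-dioxane/CH2Cl2, 0 °C → rt
Reagents that add atoms: none
Why: Acid-catalysed Friedel–Crafts alkylation in which 8 loses water to give cation 12, stabilised by the para 7-benzyloxy group and the ortho ring oxygen O1: the acylphloroglucinol should attack with one of its two equivalent free ring carbons, pseudo-axially on the half-chair cation that holds ring B pseudo-equatorial, which should set C4 as R, trans to ring B (1,3-induction from C2); the minor 2,4-cis isomer is to be removed by chromatography.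

Step 8
Reactants: 13 1-{3-[(2S,4R)-7-(benzyloxy)-2-[4-(benzyloxy)phenyl]chroman-4-yl]-2,4,6-trihydroxyphenyl}dodecan-1-one
Product: 14 (+)-myristinin A
Conditions: H2 (1 atm), 10% Pd/C, EtOAc/MeOH, rt
Reagents that add atoms: none
Why: Hydrogenolysis of the two benzyl aryl ethers should leave the hydrogen-bonded aryl ketone and the cyclic benzylic C2–O1 ether intact under one atmosphere of hydrogen with short contact, and it touches no stereocentre.

**Compound list**

1 | 2-bromo-1-[4-(benzyloxy)phenyl]ethan-1-one | O=C(CBr)c1ccc(OCc2ccccc2)cc1 | starting material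
2 | rac-2-bromo-1-[4-(benzyloxy)phenyl]ethan-1-ol | OC(CBr)c1ccc(OCc2ccccc2)cc1 | intermediate
3 | 4-(benzyloxy)-2-hydroxybenzaldehyde | O=Cc1ccc(OCc2ccccc2)cc1O | starting material
4 | rac-4-(benzyloxy)-2-{2-bromo-1-[4-(benzyloxy)phenyl]ethoxy}benzaldehyde | O=Cc1ccc(OCc2ccccc2)cc1OC(CBr)c1ccc(OCc2ccccc2)cc1 | intermediate
5 | 4-(benzyloxy)-2-({1-[4-(benzyloxy)phenyl]ethenyl}oxy)benzaldehyde | O=Cc1ccc(OCc2ccccc2)cc1OC(=C)c1ccc(OCc2ccccc2)cc1 | intermediate
6 | acyl-alkyl rhodacycle (seven-membered ring Rh–C4(=O)–C4a–C8a–O1–C2–C3; trivalent rhodium; bisphosphine and BF4 counter-ion not drawn; not isolated) | O=C1[Rh+]C[C@@H](c2ccc(OCc3ccccc3)cc2)Oc2cc(OCc3ccccc3)ccc12 | intermediate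
7 | (2S)-7-(benzyloxy)-2-[4-(benzyloxy)phenyl]chroman-4-one | O=C1C[C@@H](c2ccc(OCc3ccccc3)cc2)Oc2cc(OCc3ccccc3)ccc12 | intermediate
8 | (2S,4S)-7-(benzyloxy)-2-[4-(benzyloxy)phenyl]chroman-4-ol (2,4-cis) | O[C@H]1C[C@@H](c2ccc(OCc3ccccc3)cc2)Oc2cc(OCc3ccccc3)ccc12 | intermediate
9 | phloroglucinol (benzene-1,3,5-triol) | Oc1cc(O)cc(O)c1 | starting material
10 | dodecanoyl chloride | CCCCCCCCCCCC(=O)Cl | starting material
11 | 1-(2,4,6-trihydroxyphenyl)dodecan-1-one | CCCCCCCCCCCC(=O)c1c(O)cc(O)cc1O | intermediate
12 | (2S)-7-(benzyloxy)-2-[4-(benzyloxy)phenyl]chroman-4-ylium (flavan-4-yl cation; not isolated) | [CH+]1C[C@@H](c2ccc(OCc3ccccc3)cc2)Oc2cc(OCc3ccccc3)ccc12 | intermediate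
13 | 1-{3-[(2S,4R)-7-(benzyloxy)-2-[4-(benzyloxy)phenyl]chroman-4-yl]-2,4,6-trihydroxyphenyl}dodecan-1-one (2,4-trans) | CCCCCCCCCCCC(=O)c1c(O)cc(O)c([C@@H]2C[C@@H](c3ccc(OCc4ccccc4)cc3)Oc3cc(OCc4ccccc4)ccc32)c1O | intermediate
14 | (+)-myristinin A, 1-{2,4,6-trihydroxy-3-[(2S,4R)-7-hydroxy-2-(4-hydroxyphenyl)chroman-4-yl]phenyl}dodecan-1-one | CCCCCCCCCCCC(=O)c1c(O)cc(O)c([C@@H]2C[C@@H](c3ccc(O)cc3)Oc3cc(O)ccc32)c1O | target

**Step count**

Total step count: 8. Longest linear sequence: 7 steps (steps 1, 2, 3, 4, 5, 7 and 8).

**Steps most likely to fail**

The first is step 4, the proposed new method. What may go wrong is insertion with the reverse regiochemistry (C–C bond formation at C2 to a benzofuranone), decarbonylation after C–H activation, acid-induced condensation of the aldehyde with the enol ether, or weak enantioface discrimination. The fallback uses known chemistry: C2 comes from a reagent-controlled ketone reduction and the same C3–C4 bond is closed by carbene umpolung. Setting out from 1, Corey–Bakshi–Shibata reduction (BH3·SMe2, (S)-2-methyl-CBS-oxazaborolidine, THF, −20 °C) should give (S)-2-bromo-1-[4-(benzyloxy)phenyl]ethan-1-ol F1. Mitsunobu coupling with 3 (PPh3, DIAD, toluene, −20 °C) should invert the carbinol centre and give (R)-4-(benzyloxy)-2-{2-bromo-1-[4-(benzyloxy)phenyl]ethoxy}benzaldehyde F2. An N-heterocyclic carbene (from 3-benzyl-5-(2-hydroxyethyl)-4-methylthiazolium chloride and DBU, 1,4-dioxane) should then reverse the polarity of the formyl carbon, which displaces the primary bromide in a 6-exo-tet alkylation without touching C2. This is a known ring closure of salicylaldehyde-derived ethers to chroman-4-ones, and the route is rejoined at 7. The points to watch there are partial ionisation of the electron-rich benzylic carbinol during the Mitsunobu coupling and base-induced ring opening of the flavanone.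

The second is step 7. What may go wrong is alkylation of ring A of a second flavan unit by the cation (oligomerisation) because the acyl group lowers the nucleophilicity of the phloroglucinol ring, double alkylation of that ring, and incomplete facial selectivity at C4. The fallback changes the order of bond formation. Setting out from 8, the cation is trapped under the same acid catalysis with phloroglucinol 9 itself in large excess, a much stronger and symmetrical π-nucleophile, to give (2S,4R)-7-(benzyloxy)-2-[4-(benzyloxy)phenyl]-4-(2,4,6-trihydroxyphenyl)chromane F3. Friedel–Crafts acylation of its triol ring, the most activated ring with two equivalent free positions, with 10 (AlCl3, CH2Cl2/PhNO2, −10 °C) then comes back to the route at 13.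

The third is step 2. What may go wrong is ionisation of the electron-rich, β-brominated benzylic carbinol after activation, leading to elimination instead of etherification, and slow reaction of the hydrogen-bonded phenol. The fallback forms the O1–C2 bond at the alkene stage and bypasses steps 2 and 3. Setting out from 3, copper-catalysed vinylation of the phenol (CuI, N,N-dimethylglycine, Cs2CO3, 1,4-dioxane, 90 °C) with 1-(benzyloxy)-4-(1-bromoethenyl)benzene F4 should give 5 directly. F4 is itself made by Markovnikov addition of HBr (HBr in AcOH, 0 °C) to commercial 1-(benzyloxy)-4-ethynylbenzene.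

**Further compounds**

F1 | step 4 | (S)-2-bromo-1-[4-(benzyloxy)phenyl]ethan-1-ol | BrC[C@@H](O)c1ccc(OCc2ccccc2)cc1
F2 | step 4 | (R)-4-(benzyloxy)-2-{2-bromo-1-[4-(benzyloxy)phenyl]ethoxy}benzaldehyde | O=Cc1ccc(OCc2ccccc2)cc1O[C@@H](CBr)c1ccc(OCc2ccccc2)cc1
F3 | step 7 | (2S,4R)-7-(benzyloxy)-2-[4-(benzyloxy)phenyl]-4-(2,4,6-trihydroxyphenyl)chromane | Oc1cc(O)c([C@@H]2C[C@@H](c3ccc(OCc4ccccc4)cc3)Oc3cc(OCc4ccccc4)ccc32)c(O)c1
F4 | step 2 | 1-(benzyloxy)-4-(1-bromoethenyl)benzene | C=C(Br)c1ccc(OCc2ccccc2)cc1
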